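Amounts first: I had to choose between charging much substrate for a short time and little for a long time, and I wanted the recipe that ends with more target.

| flask | substrate | gas phase | remark | time |
|---|---|---|---|---|
| larch | 0.031 M | 4.2 mM (held) | run made earlier |  |
| alder | 0.16 M | 4.2 mM (held) | run made earlier |  |
| south-east | 0.20 M | 4.2 mM (held) |  | 2.0 d |
| north-east | 0.050 M | 4.2 mM (held) |  | 6.0 d |

- larch (time / d: target / %, substrate / %): 0.333: 6.0, 94.0; 0.833: 14.2, 82.8; 1.67: 32.2, 66.2; 2.50: 41.2, 51.5; 4.00: 53.8, 31.2; 5.00: 55.9, 25.1; 6.00: 59.4, 15.9
- alder (time / d: target / %, substrate / %): 0.833: 4.2, 95.8; 1.67: 11.6, 87.3; 2.50: 16.0, 80.9; 3.00: 21.9, 78.5; 4.00: 27.3, 69.9; 5.00: 34.1, 63.8; 6.00: 38.2, 57.8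

(scatter of a reading: 1 percentage point)

- which one finishes higher in amount of target, in percent of the substrate charged ("neither" within 2 percentage points) (south-east / north-east / neither)
- amount of target at the end, in percent of the substrate charged, south-east
- amount of target at the end, in percent of the substrate charged, north-east

- the numbers in the tables scatter by 1 percentage point (one standard deviation)
- at the start none of the gas phase is in solution

I reckoned with the fraction of substrate left, not with the target made. From each last reading I took the halving time, a pseudo-first-order half-life averaged over the run: the time, times ln(2), divided by the logarithm of charge over left.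

larch run: 2.26 d
alder run: 7.59 d

The alder run halved more slowly, so I drew a straight line through the two. Its slope, taken in larch units, is 0.566, the stretch of the halving time per charge: the part of the larch halving time that is added for each further larch charge of substrate. South-east lies a little beyond the alder charge, so its value is an extrapolation.

south-east: halving time 9.24 d, left 86.1%
north-east: halving time 3.05 d, left 25.5%

Target I read against the fraction left: larch had 32.2% at 66.2% left, alder 34.1% at 63.8% left. For north-east, the larch reading at 25.1% left gave 55.9%. For south-east, the alder share of target in what had reacted gave 12.7%.

The forecast also chose north-east, with 10.8% (8.5% to 13%) for south-east and 57% (52% to 61%) for north-east, on the grounds of “a rate limited by gas supply”. My south-east figure stood higher than its value.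

The flask gave north-east, with 57.0% against 12.5%. North-east held 18.7% as over-reacted product at 6.00 d, beside 24% substrate left. That remainder means a halving time of 2.94 d, against 3.05 d from the line with its stretch of 0.566.

    dissolved gas ⇌ dormant form (K = 42.6, k = 0.0110 /h)
    dissolved gas + target → over-reacted product (k = 1.81 /M/h)
    gas phase ⇌ dissolved gas, rate k3*(csat - [dissolved gas]) (kL = 0.153 /h)
    substrate + dissolved gas → target (k = 5.39 /M/h)

A neighbour flask, north-east with 0.12 M substrate, gets 5.94 d from the line, so 49.6% left, and the larch reading at 51.5% left is 41.2% target. Computed, it holds 49% substrate and 45.0% target.

The runs stem from a simulated flask on assumed constants, noise included.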